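## Structural features

The target is a C25 alcohol built on a bicyclo[4.4.1]undecane: the seven-membered rings B (C5, C6, C7, C8, C13, C14, C15) and C (C1–C5, C15, C14) share the bridgeheads C5 and C14 and the one-carbon bridge C15, and ring A (C8–C13) is fused to ring B along C8–C13. The core carries three alkenes and no heteroatom: the tetrasubstituted C8=C9 with its methyl group, the bridgehead C4=C5 (cis within ring C, trans within the ten-membered perimeter) and the exocyclic methylene on C1. Four stereocentres stand in a row: C14 (S), C13 (R), C12 (S) and the side-chain carbon C16 (S), with H12 trans to H13 and H13 anti to H14. The C12 side chain ends in an (E)-2-methylallylic primary alcohol. Fragile points are the 1,1-disubstituted and bridgehead alkenes (acid-induced migration), the skipped C4=C5/C7 relationship across C6, and the allylic alcohol (ionisation, oxidation). The real difficulty is the bridged seven–seven ring pair with its bridgehead alkene, together with the C13–C14 relationship next to the ring A stereocentre. The key step exploits the fact that ring C plus the bridge (C14, C1–C4, C5, C15) is a cycloheptatrienone in disguise, and that the other four atoms of ring B (C6, C7, C8, C13) are a 1,3-diene reaching out of ring A.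

## Logic of the disconnections

28 is returned to its silyl ether 27, and the C9–CH3 bond of 27 is cut. The methyl group is placed on the enol triflate 26, which comes from enone 23 by conjugate reduction and trapping of the C8=C9 enolate (24, 25). The reason is that a site-specific enolate fixes the position of the tetrasubstituted alkene. The gain is that ring A goes back to the oxidised form of an allylic ether. The demand is a hydride addition at C7 without base, because C6–H2 of 23 is flanked by the carbonyl-conjugated alkene and by C4=C5.

The exocyclic C1=CH2 bond of 23 (through 22 and 21) is cut back to ketone 20. The reason is that C1 then carries an oxygen, the only handle that ring C can receive from a diene. The gain is one carbon fewer. The demand is that the methylenation is run while C1 is the only carbonyl in the molecule.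

In 20 no carbon–carbon bond is cut. The C1 carbonyl and C4=C5 are traced through 19 and 18 to the cis-diol 17 and the endoperoxide 16, that is, to one molecule of oxygen added across C1/C4 of the ring C diene of 15. C4=C5 arises by loss of the C4 oxygen together with H5, and C2=C3 is removed by conjugate reduction. The reason is that the cis-locked diene is the only π system of 15 that adds oxygen in a [4+2] sense. The gain is an unfunctionalised ring C. The demand is twofold: the two diene ends must be told apart (oxygen kept at C1, lost at C4), and the elimination must reach a bridgehead hydrogen.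

The two C15–H bonds of 15 are exchanged for the carbonyl oxygen of 12 (through 14 and 13). The reason is that the one-carbon bridge then is the carbonyl carbon of a troponoid. The demand is a deoxygenation that passes a C15 radical flanked by the diene.

12 is cut at C13–C14 and C5–C6 into 10 and 11. This removes both seven-membered rings and three stereocentres at once and leaves a bought seven-carbon partner and a monocyclic diene. The demand is periselectivity ([6+4] against [4+2]), exo geometry and addition to one face of 10.

In 10 the C7–C8 bond is cut (vinyl group from a tin reagent, iodide 9). The C9 oxygen centre of 9/8 is traced to ketone 7 and the C8–I bond to enone 6. The gain is a plain 4-substituted cyclohexenone. The demand is a reduction that sets C9 cis to the side chain against the substrate's own preference.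

6 is traced through 5 to 4 by removing the silyl group and the oxygen on the (E)-methyl group of the side chain. The demand is an allylic oxidation that ignores the enone.

4 is cut at C11–C12 and C8–C13 (conjugate addition, then aldol condensation through 3) into 1 and 2. 1 supplies C16 and the whole side chain. The demand is that C12 be set by a catalyst, since C16 exerts little control.

## Other disconnections considered

Alternative 1: The cut is at C3–C4 and C5–C15. Forward, [Rh(CO)2Cl]2 would join the 1-silyloxy-1-vinylcyclopropane of A1 to the alkyne tethered through ring A in an intramolecular [5+2] cycloaddition, closing rings B and C and giving the silyl enol ether A2.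
- In favour: A2 already holds C15 as CH2, the bridgehead C4=C5 (from the alkyne), the C1 oxygen in the right place and a finished ring A. Hydrolysis, methylenation and desilylation would finish the synthesis. On the endgame and on the C1/C4 differentiation this plan is better than the chosen one.
- Against: the tether joins the alkyne to a cyclopropane carbon, so the reaction must run in the bridged (type 2) mode and close a seven-membered ring, which is much less documented than the fused mode. C14 has to be set beforehand on a trans-disubstituted cyclopropane next to C13 under acyclic control. The metal must open the C1–C15 and not the C1–C14 bond. A1 needs the tetrasubstituted C8=C9 with a butynyl chain before the key step.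
- Comparison: on structure the two plans are equal in making both seven-membered rings in one step. On mechanism the chosen thermal step sets C13 and C14 together from a cyclic diene, whereas here C14 is carried in. On step economy the alternative is shorter after the key step and longer before it.

Alternative 2: The cut is at C14–C15 and, temporarily, between C3 and the nitro carbon. Forward, heating A3 would let the 2-substituted diene add to the tethered (E)-nitroalkene in a type 2 intramolecular Diels–Alder reaction, giving the nitro-substituted bicyclo[4.3.1]decene A4.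
- In favour: the type 2 mode is a proven entry to bridgehead alkenes, the nitroalkene is a strong dienophile, and C15 arrives as CH2. The bridgehead alkene is obtained by construction, which is better than in the chosen plan.
- Against: ring C is one carbon short. Conversion of the nitro group to the ketone and a one-carbon ring expansion must insert the new carbon between C1 and C3 and not between C1 and C14. The relation of C14 to C13 depends on the tether conformation in a transition state that closes a seven-membered ring. A3 again needs the tetrasubstituted ring A alkene early.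
- Comparison: on structure the alternative builds ring B and only a precursor of ring C, whereas the chosen step builds both rings at full size. On mechanism both are thermal and substrate-controlled, so they are equal in that respect. On step economy the alternative should be shorter after the key step, and its precursor is longer than the seven-step route to 10.

Alternative 3: The cut is at C2–C3 and C14–C15. Forward, Rh2(DOSP)4 (dirhodium tetrakis[N-(p-dodecylphenylsulfonyl)prolinate]) of the enantiomeric series that gives the drawn C14 configuration would convert the vinyldiazo ester A5 into a vinylcarbenoid that cyclopropanates the monosubstituted alkene of diene A6; the cis-divinylcyclopropane would rearrange to the cycloheptadiene A7.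
- In favour: C14 is set by the catalyst and not by the facial bias of a substrate, which is better than in the chosen plan. The C1 oxygen and C4=C5 are placed by construction, and the step is convergent.
- Against: only ring C is closed. Ring B still has to be made by a seven-membered ring closure at C7–C8 next to the C13 centre, the C2 ester carbon has to be removed, and the C9 ketone still has to become the methyl-bearing alkene. The chiral catalyst meets a chiral substrate, so a mismatched pairing is possible.
- Comparison: on structure the chosen step forms two rings and two skeletal bonds of the bicycle, the alternative one ring. On mechanism the alternative is catalyst-controlled and stereospecific, the chosen one substrate-controlled. On step economy the two should be about equal, since the work saved on ring C is spent on ring B and on the extra carbon.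

Key step: step 8

Remarks on the chemistry:
- Of the two C9 epimers of the dienyl silyl ether, the one with the silyloxy group cis to the C12 side chain (10) is made on purpose. In the trans epimer the two allylic substituents of ring A would sit on opposite faces of the diene and the facial bias of the cycloaddition would be lost. The C9 centre is erased at 23.
- 13 and 14 are carried as C15 epimer mixtures, since C15 becomes CH2 in 15.

## Route

Step 1
Reactants: 1 (S)-citronellal; 2 methyl vinyl ketone
Product: 4 (4S)-4-[(2S)-6-methylhept-5-en-2-yl]cyclohex-2-en-1-one, via keto-aldehyde 3 (not isolated)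
Conditions: (S)-2-[methoxy(diphenyl)methyl]pyrrolidine (5 mol %), ethyl 3,4-dihydroxybenzoate (20 mol %), neat, 4 °C; then LiOH (cat.), iPrOH, rt
Reagents that add atoms: none
Why: Enamine-mediated Michael addition followed by intramolecular aldol condensation (Robinson-type annulation of an aldehyde). The (S)-diarylprolinol ether shields one face of the E-enamine, so C12 should form with the S configuration under catalyst control; C16 is carried in unchanged from 1.

Step 2
Reactants: 4 (4S)-4-[(2S)-6-methylhept-5-en-2-yl]cyclohex-2-en-1-one
Product: 5 (4S)-4-[(2S,5E)-7-hydroxy-6-methylhept-5-en-2-yl]cyclohex-2-en-1-one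
Conditions: SeO2 (0.3 equiv), tBuOOH (2.5 equiv), salicylic acid (10 mol %), CH2Cl2, rt
Reagents that add atoms: tert-butyl hydroperoxide, CC(C)(C)OO; selenium dioxide, O=[Se]=O (carrier of the oxygen, catalytic)
Why: Selenium dioxide allylic oxidation (ene reaction, then [2,3] shift) attacks the electron-rich trisubstituted alkene at its (E)-methyl group. The enone alkene is too electron-poor for the ene step, and ketone α-oxidation needs far higher temperature.

Step 3
Reactants: 5 (4S)-4-[(2S,5E)-7-hydroxy-6-methylhept-5-en-2-yl]cyclohex-2-en-1-one
Product: 6 tert-butyldiphenylsilyl ether of 5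
Conditions: TBDPSCl, imidazole, CH2Cl2, 0 °C to rt
Reagents that add atoms: tert-butyldiphenylsilyl chloride, CC(C)(C)[Si](Cl)(c1ccccc1)c1ccccc1
Why: Standard silylation of a primary alcohol. The TBDPS group is chosen because it survives the later acid-mediated removal of the C9 triethylsilyl group.

Step 4
Reactants: 6 tert-butyldiphenylsilyl ether of 5
Product: 7 (4S)-2-iodo enone
Conditions: I2, pyridine, CH2Cl2, 0 °C to rt
Reagents that add atoms: iodine, II
Why: α-Iodination of a cyclic enone by conjugate addition of pyridine, iodination of the enolate and elimination. The side-chain alkene, deactivated by its allylic oxygen, should only add iodine reversibly.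

Step 5
Reactants: 7 (4S)-2-iodo enone
Product: 8 (1S,4S)-2-iodocyclohex-2-en-1-ol with the hydroxyl cis to the side chain
Conditions: (R)-2-methyl-CBS-oxazaborolidine (0.3 equiv), catecholborane, toluene, −78 °C
Reagents that add atoms: none
Why: Corey–Bakshi–Shibata reduction in which the iodoalkenyl arm is the large group. The (R)-catalyst should deliver hydride to give the (9S) alcohol, cis to the C12 side chain, overriding the weak bias of the remote C12 centre; catecholborane leaves the alkenes alone.

Step 6
Reactants: 8 (1S,4S)-2-iodocyclohex-2-en-1-ol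
Product: 9 triethylsilyl ether of 8
Conditions: TESCl, imidazole, DMF, 0 °C
Reagents that add atoms: triethylsilyl chloride, CC[Si](Cl)(CC)CC
Why: Silylation of a secondary allylic alcohol. The triethylsilyl group is bulky enough to shield one diene face and can later be removed without touching the TBDPS ether.

Step 7
Reactants: 9 triethylsilyl ether of 8
Product: 10 ring A diene, (1S,4S)-4-substituted 2-vinylcyclohex-2-en-1-yl triethylsilyl ether
Conditions: tributyl(vinyl)stannane, Pd2(dba)3 (2.5 mol %), AsPh3, CuI (10 mol %), NMP, rt to 40 °C
Reagents that add atoms: tributyl(vinyl)stannane, C=C[Sn](CCCC)(CCCC)CCCC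
Why: Stille coupling of an alkenyl iodide with a vinylstannane under mild, non-basic conditions. The C8=C13 geometry is fixed by the ring and no stereocentre is touched.

Step 8
Reactants: 10 ring A diene; 11 tropone
Product: 12 tricyclic trienone (bicyclo[4.4.1]undeca-2,4,8-trien-11-one fused to ring A)
Conditions: 11 (3 equiv), toluene, BHT (cat.), 110 °C, sealed tube
Reagents that add atoms: none
Why: Concerted thermal [6π+4π] cycloaddition, suprafacial on both partners, of the tropone triene (C14, C1–C4, C5) with the s-cis diene C6=C7–C8=C13; the closest known reaction type is the thermal [6+4] addition of tropone to acyclic and semicyclic 1,3-dienes, which gives bicyclo[4.4.1]undeca-2,4,8-trien-11-ones. Ring B is closed by the two new σ bonds C13–C14 and C5–C6 in a bimolecular annulation across the two α-carbons of 11, and ring C, brought in as the ring of 11, becomes the second seven-membered ring of the bridged pair as C15 turns into the one-carbon bridge. C13 is set by the diene face: the C9 silyloxy group and the C12 side chain lie on the same face of ring A, so 11 should add to the other face and the new C13–C14 bond should be trans to the side chain. C14, and with it C5 (tied to C14 by the bridge), is set by the exo transition state, in which the carbonyl lies over the inner diene carbons C7/C8 and the antibonding secondary overlap of the endo arrangement is avoided; this places H13 anti to H14. The step needs periselectivity for [6+4] over the [4+2] modes, exo geometry and facial selectivity. The first two rest on the pairing of the tropone LUMO with the HOMO of an alkyl-substituted diene at moderate temperature, below that of the Cope isomerisation of the adduct; the C9 substituent disfavours the s-trans rotamer by allylic strain; and the cis-1,4 substituents of 10 supply the facial bias.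

Step 9
Reactants: 12 tricyclic trienone
Product: 13 C15 alcohol (epimer mixture at C15)
Conditions: NaBH4, MeOH/CH2Cl2, 0 °C
Reagents that add atoms: none
Why: Borohydride reduction of the bridging ketone, the only carbonyl present. The C15 configuration is irrelevant because the centre becomes CH2 in step 11.

Step 10
Reactants: 13 C15 alcohol
Product: 14 C15 O-(imidazole-1-carbothioate)
Conditions: 1,1'-thiocarbonyldiimidazole, DMAP (cat.), ClCH2CH2Cl, 70 °C
Reagents that add atoms: 1,1'-thiocarbonyldiimidazole, S=C(n1ccnc1)n1ccnc1
Why: Thioacylation of a secondary alcohol for Barton–McCombie deoxygenation. No syn β-hydrogen can give a permissible alkene from C15, so thermal elimination is not a concern.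

Step 11
Reactants: 14 C15 O-(imidazole-1-carbothioate)
Product: 15 tricyclic triene with C15 as CH2
Conditions: Bu3SnH (5 equiv, 0.5 M), (PhSe)2 (10 mol %), AIBN (cat.), toluene, 80 °C
Reagents that add atoms: none
Why: Barton–McCombie radical deoxygenation. Benzeneselenol, formed in the flask from the diselenide, is a very fast hydrogen donor and should trap the C15 radical before it can add to the flanking diene (homoallyl to cyclopropylcarbinyl rearrangement).

Step 12
Reactants: 15 tricyclic triene
Product: 17 cis-C1/C4 diol of ring C (C2=C3 kept), via endoperoxide 16 (not isolated)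
Conditions: O2, tetraphenylporphyrin (cat.), visible light, CH2Cl2, −40 °C; then thiourea, MeOH, −40 °C to rt
Reagents that add atoms: oxygen (as singlet oxygen), O=O
Why: [4+2] Cycloaddition of singlet oxygen to the cis-locked diene, then reduction of the O–O bond. Oxygen should add to the ring C face turned away from the bulkier ring B bridge, which puts both hydroxyls cis to H5 and H14. The two trisubstituted alkenes each carry an allylic silyloxy group, which slows the competing ene reaction.

Step 13
Reactants: 17 cis-C1/C4 diol
Product: 18 C1 alcohol with the C2=C3–C4=C5 diene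
Conditions: Burgess reagent (1.05 equiv), THF/benzene, 0 °C to 50 °C
Reagents that add atoms: none
Why: Burgess dehydration (syn elimination through the sulfamate ester). The C4 hydroxyl lies on the flank of ring C next to the C6 methylene, whereas the C1 hydroxyl is next to C14 with the ring junction carbon C13 behind it, so the reagent should take C4–OH. The C4 oxygen is cis to H5 and becomes syn-periplanar when the C3–C4–C5–C15 torsion closes, and C3 is sp2, so H5 is the only hydrogen that can be lost.

Step 14
Reactants: 18 C1 alcohol with the C2=C3–C4=C5 diene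
Product: 19 C1 ketone conjugated with C2=C3–C4=C5 (dienone)
Conditions: Dess–Martin periodinane, pyridine, CH2Cl2, 0 °C
Reagents that add atoms: none
Why: Mild buffered oxidation of a dienylic secondary alcohol. C14 is a bridgehead and cannot enolise in a way that moves the diene.

Step 15
Reactants: 19 dienone
Product: 20 C1 ketone with C4=C5 (C2 and C3 saturated)
Conditions: [(Ph3P)CuH]6 (0.4 equiv), toluene, rt; aq NH4Cl work-up
Reagents that add atoms: none
Why: Copper hydride conjugate reduction. Hydride should go to the β-carbon C3 (a CH) and not to the fully substituted δ-carbon C5, as with dienones whose δ-carbon bears no hydrogen. Isolated alkenes and silyl ethers are inert, and protonation at C2 leaves C4=C5 out of conjugation.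

Step 16
Reactants: 20 C1 ketone with C4=C5
Product: 21 C1 exocyclic methylene compound
Conditions: Ph3PCH3Br, KOtBu, THF, 0 °C to rt
Reagents that add atoms: methyltriphenylphosphonium bromide, C[P+](c1ccccc1)(c1ccccc1)c1ccccc1.[Br-]
Why: Wittig methylenation of the only carbonyl group. C14 is a bridgehead and is not epimerised, and no conjugated carbonyl is present at this stage to be deprotonated.

Step 17
Reactants: 21 C1 exocyclic methylene compound
Product: 22 C9 allylic alcohol
Conditions: PPTS (cat.), MeOH/CH2Cl2, 0 °C to rt
Reagents that add atoms: none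
Why: Mild acid solvolysis removes the triethylsilyl ether and leaves the primary TBDPS ether. The acid is too weak to shift the 1,1-disubstituted or bridgehead alkene.

Step 18
Reactants: 22 C9 allylic alcohol
Product: 23 C9 enone (C9=O conjugated with C7=C8)
Conditions: Dess–Martin periodinane, pyridine, CH2Cl2, 0 °C to rt
Reagents that add atoms: none
Why: Neutral oxidation of the allylic alcohol; this erases the C9 centre. Base is avoided because C6–H2 of 23 lies between the enone and C4=C5.

Step 19
Reactants: 23 C9 enone
Product: 26 C8=C9 enol triflate, via silyl enol ether 24 (not isolated), via lithium enolate 25 (not isolated)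
Conditions: [(Ph3P)CuH]6, TMSCl, toluene/THF, −40 °C to rt; then MeLi, THF, 0 °C; then PhNTf2, −78 °C to rt
Reagents that add atoms: N-phenylbis(trifluoromethanesulfonimide), O=S(=O)(N(c1ccccc1)S(=O)(=O)C(F)(F)F)C(F)(F)F
Why: Non-basic copper hydride conjugate reduction places hydrogen on C7 and, with silyl trapping, fixes the enol double bond at C8=C9. Cleavage of the silyl enol ether with methyllithium and O-triflation of the resulting enolate then give the tetrasubstituted enol triflate without enolate equilibration.

Step 20
Reactants: 26 C8=C9 enol triflate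
Product: 27 tert-butyldiphenylsilyl ether of the target
Conditions: Me2CuLi (from CuI and MeLi), Et2O/THF, −20 °C to 0 °C
Reagents that add atoms: lithium dimethylcuprate, [Li+].C[Cu-]C
Why: Coupling of an enol triflate with a lithium dialkylcuprate installs the C9 methyl group with retention of the alkene position. The other alkenes and the silyl ether do not react.

Step 21
Reactants: 27 tert-butyldiphenylsilyl ether of the target
Product: 28 target CNP0289180.1
Conditions: TBAF, THF, 0 °C to rt
Reagents that add atoms: none
Why: Fluoride cleavage of the silyl ether under basic, non-acidic conditions, so the exocyclic and bridgehead alkenes and the allylic alcohol are not exposed to acid.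

## Compound list

1 | (S)-citronellal, (3S)-3,7-dimethyloct-6-enal | O=CC[C@@H](C)CCC=C(C)C | starting material
2 | methyl vinyl ketone (but-3-en-2-one) | CC(=O)C=C | starting material
3 | (2S)-2-[(2S)-6-methylhept-5-en-2-yl]-5-oxohexanal | O=C[C@H]([C@@H](C)CCC=C(C)C)CCC(C)=O | intermediate (not isolated)
4 | (4S)-4-[(2S)-6-methylhept-5-en-2-yl]cyclohex-2-en-1-one | O=C1C=C[C@H]([C@@H](C)CCC=C(C)C)CC1 | intermediate
5 | (4S)-4-[(2S,5E)-7-hydroxy-6-methylhept-5-en-2-yl]cyclohex-2-en-1-one | O=C1C=C[C@H]([C@@H](C)CC/C=C(\C)CO)CC1 | intermediate
6 | (4S)-4-[(2S,5E)-7-(tert-butyldiphenylsilyloxy)-6-methylhept-5-en-2-yl]cyclohex-2-en-1-one | O=C1C=C[C@H]([C@@H](C)CC/C=C(\C)CO[Si](c2ccccc2)(c2ccccc2)C(C)(C)C)CC1 | intermediate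
7 | (4S)-2-iodo-4-[(2S,5E)-7-(tert-butyldiphenylsilyloxy)-6-methylhept-5-en-2-yl]cyclohex-2-en-1-one | O=C1C(I)=C[C@H]([C@@H](C)CC/C=C(\C)CO[Si](c2ccccc2)(c2ccccc2)C(C)(C)C)CC1 | intermediate
8 | (1S,4S)-2-iodo-4-[(2S,5E)-7-(tert-butyldiphenylsilyloxy)-6-methylhept-5-en-2-yl]cyclohex-2-en-1-ol (hydroxyl cis to the side chain) | IC1=C[C@H]([C@@H](C)CC/C=C(\C)CO[Si](c2ccccc2)(c2ccccc2)C(C)(C)C)CC[C@@H]1O | intermediate
9 | triethylsilyl ether of 8 | IC1=C[C@H]([C@@H](C)CC/C=C(\C)CO[Si](c2ccccc2)(c2ccccc2)C(C)(C)C)CC[C@@H]1O[Si](CC)(CC)CC | intermediate
10 | ring A diene, (1S,4S)-4-[(2S,5E)-7-(tert-butyldiphenylsilyloxy)-6-methylhept-5-en-2-yl]-2-vinylcyclohex-2-en-1-yl triethylsilyl ether (C6=C7–C8=C13 diene, C9 silyloxy cis to the C12 side chain) | C=CC1=C[C@H]([C@@H](C)CC/C=C(\C)CO[Si](c2ccccc2)(c2ccccc2)C(C)(C)C)CC[C@@H]1O[Si](CC)(CC)CC | intermediate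
11 | tropone (cyclohepta-2,4,6-trien-1-one) | O=C1C=CC=CC=C1 | starting material
12 | tricyclic trienone: ring A-fused bicyclo[4.4.1]undeca-2,4,8-trien-11-one (C1=C2–C3=C4, C7=C8, C15=O; H13 anti to H14; C13–C14 bond trans to the C12 side chain; C9 triethylsilyloxy) | C1=CC=C[C@H]2CC=C3[C@@H](O[Si](CC)(CC)CC)CC[C@@H]([C@@H](C)CC/C=C(\C)CO[Si](c4ccccc4)(c4ccccc4)C(C)(C)C)[C@@H]3[C@@H]1C2=O | intermediate
13 | C15 alcohol of 12 (both C15 epimers) | C1=CC=C[C@H]2CC=C3[C@@H](O[Si](CC)(CC)CC)CC[C@@H]([C@@H](C)CC/C=C(\C)CO[Si](c4ccccc4)(c4ccccc4)C(C)(C)C)[C@@H]3[C@@H]1C2O | intermediate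
14 | C15 O-(1H-imidazole-1-carbothioate) of 13 | C1=CC=C[C@H]2CC=C3[C@@H](O[Si](CC)(CC)CC)CC[C@@H]([C@@H](C)CC/C=C(\C)CO[Si](c4ccccc4)(c4ccccc4)C(C)(C)C)[C@@H]3[C@@H]1C2OC(=S)n1ccnc1 | intermediate
15 | tricyclic triene with C15 as CH2 (ring C 1,3-diene, C7=C8) | C1=CC=C[C@H]2CC=C3[C@@H](O[Si](CC)(CC)CC)CC[C@@H]([C@@H](C)CC/C=C(\C)CO[Si](c4ccccc4)(c4ccccc4)C(C)(C)C)[C@@H]3[C@@H]1C2 | intermediate
16 | C1,C4-endoperoxide of 15 (O–O bridge cis to H5 and H14, C2=C3) | [C@H]12C=C[C@H](OO1)[C@H]3CC=C4[C@@H](O[Si](CC)(CC)CC)CC[C@@H]([C@@H](C)CC/C=C(\C)CO[Si](c5ccccc5)(c5ccccc5)C(C)(C)C)[C@@H]4[C@@H]2C3 | intermediate (not isolated)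
17 | cis-C1,C4-diol with C2=C3 (both hydroxyls cis to H5 and H14) | O[C@@H]1C=C[C@H](O)[C@H]2CC=C3[C@@H](O[Si](CC)(CC)CC)CC[C@@H]([C@@H](C)CC/C=C(\C)CO[Si](c4ccccc4)(c4ccccc4)C(C)(C)C)[C@@H]3[C@@H]1C2 | intermediate
18 | C1 alcohol with the C2=C3–C4=C5 diene | O[C@@H]1C=CC=C2CC=C3[C@@H](O[Si](CC)(CC)CC)CC[C@@H]([C@@H](C)CC/C=C(\C)CO[Si](c4ccccc4)(c4ccccc4)C(C)(C)C)[C@@H]3[C@@H]1C2 | intermediate
19 | C1 ketone conjugated with C2=C3–C4=C5 | O=C1C=CC=C2CC=C3[C@@H](O[Si](CC)(CC)CC)CC[C@@H]([C@@H](C)CC/C=C(\C)CO[Si](c4ccccc4)(c4ccccc4)C(C)(C)C)[C@@H]3[C@@H]1C2 | intermediate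
20 | C1 ketone with bridgehead C4=C5 (C2, C3 saturated) | O=C1CCC=C2CC=C3[C@@H](O[Si](CC)(CC)CC)CC[C@@H]([C@@H](C)CC/C=C(\C)CO[Si](c4ccccc4)(c4ccccc4)C(C)(C)C)[C@@H]3[C@@H]1C2 | intermediate
21 | C1 exocyclic methylene compound (C4=C5, C7=C8, C9 triethylsilyloxy) | C=C1CCC=C2CC=C3[C@@H](O[Si](CC)(CC)CC)CC[C@@H]([C@@H](C)CC/C=C(\C)CO[Si](c4ccccc4)(c4ccccc4)C(C)(C)C)[C@@H]3[C@@H]1C2 | intermediate
22 | C9 allylic alcohol of 21 | C=C1CCC=C2CC=C3[C@@H](O)CC[C@@H]([C@@H](C)CC/C=C(\C)CO[Si](c4ccccc4)(c4ccccc4)C(C)(C)C)[C@@H]3[C@@H]1C2 | intermediate
23 | C9 enone (C9=O conjugated with C7=C8) | C=C1CCC=C2CC=C3C(=O)CC[C@@H]([C@@H](C)CC/C=C(\C)CO[Si](c4ccccc4)(c4ccccc4)C(C)(C)C)[C@@H]3[C@@H]1C2 | intermediate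
24 | C8=C9 trimethylsilyl enol ether | C=C1CCC=C2CCC3=C(O[Si](C)(C)C)CC[C@@H]([C@@H](C)CC/C=C(\C)CO[Si](c4ccccc4)(c4ccccc4)C(C)(C)C)[C@@H]3[C@@H]1C2 | intermediate (not isolated)
25 | C8=C9 lithium enolate | [Li+].C=C1CCC=C2CCC3=C([O-])CC[C@@H]([C@@H](C)CC/C=C(\C)CO[Si](c4ccccc4)(c4ccccc4)C(C)(C)C)[C@@H]3[C@@H]1C2 | intermediate (not isolated)
26 | C8=C9 enol trifluoromethanesulfonate | C=C1CCC=C2CCC3=C(OS(=O)(=O)C(F)(F)F)CC[C@@H]([C@@H](C)CC/C=C(\C)CO[Si](c4ccccc4)(c4ccccc4)C(C)(C)C)[C@@H]3[C@@H]1C2 | intermediate
27 | tert-butyldiphenylsilyl ether of the target | C=C1CCC=C2CCC3=C(C)CC[C@@H]([C@@H](C)CC/C=C(\C)CO[Si](c4ccccc4)(c4ccccc4)C(C)(C)C)[C@@H]3[C@@H]1C2 | intermediate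
28 | CNP0289180.1 | C=C1CCC=C2CCC3=C(C)CC[C@@H]([C@@H](C)CC/C=C(\C)CO)[C@@H]3[C@@H]1C2 | target

## Step count and least certain steps

Total step count: 21. Longest linear sequence: 21 steps from 1 (2 and 11 are bought and enter in steps 1 and 8).

**Step 8 (key step).** The most likely failures are:
- diversion into [4+2] pathways (tropone reacting as a diene with the vinyl group, or as a dienophile), because the [6+4] mode is only modestly favoured for acyclic diene termini;
- slow reaction with thermal decay of 10;
- leakage of facial selectivity if the silyl ether shields less than expected.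

Fallback: the steric bias is replaced by a hydrogen-bond tether. 7 is reduced with the enantiomeric oxazaborolidine to the trans iodo alcohol F1 and vinylated to the trans dienol F2. F2 is heated with 11 in a non-polar solvent; the free hydroxyl, now on the face opposite to the side chain, can bind the tropone carbonyl in the exo arrangement and so hold and activate 11 on the desired face, giving the hydroxy trienone F3. Mitsunobu inversion with 4-nitrobenzoic acid to the cis ester F4, methanolysis to the cis hydroxy trienone F5 and silylation return the material to 12.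

**Step 13.** Two processes may spoil it:
- sulfamate formation at the C1 instead of the C4 hydroxyl, since both are secondary and allylic and differ only in the crowding of their flanks;
- ionisation of the allylic sulfamate with return at C2 instead of syn elimination towards the bridgehead hydrogen.

Fallback: the two ends are told apart by a metal that must approach from the ring B side. 17 is converted into the bis(methyl carbonate) F6. Zerovalent palladium (Pd(PPh3)4) with thiophenol should ionise the carbonate at C4, whose rear flank is the C6 methylene, rather than at C1, whose rear flank is the ring junction carbon C13. The thiolate then attacks the allyl complex anti to the metal, giving the C4 phenyl sulfide F7 with overall retention. Oxidation with NaIO4 to the sulfoxide F8 and thermal syn elimination of the sulfoxide (cis to H5) give the dienyl carbonate F9, and methanolysis (K2CO3, MeOH) returns the material to 18.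

**Step 11.** The C15 radical is homoallylic to the ring C diene on both sides. Ring closure onto C1 or C4 to an allyl-stabilised cyclopropylcarbinyl radical, followed by reopening with vinyl migration or by direct reduction, would change the skeleton. Fallback: a non-radical removal of the carbonyl oxygen from 12. Condensation with 1,2-bis(tert-butyldimethylsilyl)hydrazine (Sc(OTf)3 cat.) gives the N-silyl hydrazone F10, and Wolff–Kishner reduction under mild conditions (KOtBu, tBuOH, DMSO, rt to 60 °C), in which the carbanion is protonated as it forms, returns the material to 15 and replaces steps 9–11.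

**Step 19.** Possible failures are 1,2- instead of 1,4-delivery of hydride, loss of the enolate position during the silyl-to-lithium-to-triflate relay, and proton loss from C6 of 23 with migration of the ring alkenes. Fallback: the methyl carbon is brought in as a methylene and the alkene is set by hydrogen addition. Starting from 20:
- the triethylsilyl group is removed (PPTS, MeOH) to give the hydroxy ketone F11;
- Dess–Martin oxidation gives the keto enone F12;
- both carbonyls are methylenated without base (Cp2TiMe2, toluene, 70 °C) to the pentaene F13;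
- (η6-naphthalene)Cr(CO)3-catalysed 1,4-hydrogenation, which is specific for the s-cis diene C7=C8–C9=CH2, adds hydrogen at C7 and at the exocyclic carbon and returns the material to 27.

This path is held in reserve because the chromium catalyst may also shift hydrogen from C6.

## Further compounds

F1 | step 8 | (1R,4S)-2-iodo-4-[(2S,5E)-7-(tert-butyldiphenylsilyloxy)-6-methylhept-5-en-2-yl]cyclohex-2-en-1-ol (hydroxyl trans to the side chain) | IC1=C[C@H]([C@@H](C)CC/C=C(\C)CO[Si](c2ccccc2)(c2ccccc2)C(C)(C)C)CC[C@H]1O
F2 | step 8 | trans dienol, (1R,4S)-4-substituted 2-vinylcyclohex-2-en-1-ol | C=CC1=C[C@H]([C@@H](C)CC/C=C(\C)CO[Si](c2ccccc2)(c2ccccc2)C(C)(C)C)CC[C@H]1O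
F3 | step 8 | hydroxy trienone, C9 epimer of 12 with free hydroxyl | C1=CC=C[C@H]2CC=C3[C@H](O)CC[C@@H]([C@@H](C)CC/C=C(\C)CO[Si](c4ccccc4)(c4ccccc4)C(C)(C)C)[C@@H]3[C@@H]1C2=O
F4 | step 8 | C9 4-nitrobenzoate with the configuration of 12 | C1=CC=C[C@H]2CC=C3[C@@H](OC(=O)c4ccc(cc4)[N+](=O)[O-])CC[C@@H]([C@@H](C)CC/C=C(\C)CO[Si](c4ccccc4)(c4ccccc4)C(C)(C)C)[C@@H]3[C@@H]1C2=O
F5 | step 8 | cis hydroxy trienone (12 without the triethylsilyl group) | C1=CC=C[C@H]2CC=C3[C@@H](O)CC[C@@H]([C@@H](C)CC/C=C(\C)CO[Si](c4ccccc4)(c4ccccc4)C(C)(C)C)[C@@H]3[C@@H]1C2=O
F6 | step 13 | C1,C4-bis(methyl carbonate) of 17 | COC(=O)O[C@@H]1C=C[C@H](OC(=O)OC)[C@H]2CC=C3[C@@H](O[Si](CC)(CC)CC)CC[C@@H]([C@@H](C)CC/C=C(\C)CO[Si](c4ccccc4)(c4ccccc4)C(C)(C)C)[C@@H]3[C@@H]1C2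
F7 | step 13 | C4 phenyl sulfide, C1 methyl carbonate | COC(=O)O[C@@H]1C=C[C@H](Sc4ccccc4)[C@H]2CC=C3[C@@H](O[Si](CC)(CC)CC)CC[C@@H]([C@@H](C)CC/C=C(\C)CO[Si](c4ccccc4)(c4ccccc4)C(C)(C)C)[C@@H]3[C@@H]1C2
F8 | step 13 | C4 phenyl sulfoxide, C1 methyl carbonate | COC(=O)O[C@@H]1C=C[C@H](S(=O)c4ccccc4)[C@H]2CC=C3[C@@H](O[Si](CC)(CC)CC)CC[C@@H]([C@@H](C)CC/C=C(\C)CO[Si](c4ccccc4)(c4ccccc4)C(C)(C)C)[C@@H]3[C@@H]1C2
F9 | step 13 | methyl carbonate of 18 | COC(=O)O[C@@H]1C=CC=C2CC=C3[C@@H](O[Si](CC)(CC)CC)CC[C@@H]([C@@H](C)CC/C=C(\C)CO[Si](c4ccccc4)(c4ccccc4)C(C)(C)C)[C@@H]3[C@@H]1C2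
F10 | step 11 | N-(tert-butyldimethylsilyl)hydrazone of 12 | C1=CC=C[C@H]2CC=C3[C@@H](O[Si](CC)(CC)CC)CC[C@@H]([C@@H](C)CC/C=C(\C)CO[Si](c4ccccc4)(c4ccccc4)C(C)(C)C)[C@@H]3[C@@H]1C2=NN[Si](C)(C)C(C)(C)C
F11 | step 19 | C1 ketone with free C9 alcohol | O=C1CCC=C2CC=C3[C@@H](O)CC[C@@H]([C@@H](C)CC/C=C(\C)CO[Si](c4ccccc4)(c4ccccc4)C(C)(C)C)[C@@H]3[C@@H]1C2
F12 | step 19 | C1 ketone, C9 enone | O=C1CCC=C2CC=C3C(=O)CC[C@@H]([C@@H](C)CC/C=C(\C)CO[Si](c4ccccc4)(c4ccccc4)C(C)(C)C)[C@@H]3[C@@H]1C2
F13 | step 19 | pentaene with methylene groups on C1 and C9 | C=C1CCC=C2CC=C3C(=C)CC[C@@H]([C@@H](C)CC/C=C(\C)CO[Si](c4ccccc4)(c4ccccc4)C(C)(C)C)[C@@H]3[C@@H]1C2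
A1 | alternative 1 | ring A carrying a but-3-ynyl chain on C8 and a 1-(tert-butyldimethylsilyloxy)-1-vinylcyclopropane on C13 (configuration at the silyloxy carbon open) | C#CCCC1=C(C)CC[C@@H]([C@@H](C)CC/C=C(\C)CO[Si](C)(C)C(C)(C)C)[C@@H]1[C@@H]1CC1(O[Si](C)(C)C(C)(C)C)C=C
A2 | alternative 1 | tricyclic C1 silyl enol ether with the C4=C5 bridgehead alkene | CC(C)(C)[Si](C)(C)OC1=CCC=C2CCC3=C(C)CC[C@@H]([C@@H](C)CC/C=C(\C)CO[Si](C)(C)C(C)(C)C)[C@@H]3[C@@H]1C2
A3 | alternative 2 | ring A carrying a 3-methylenepent-4-enyl chain on C8 and an (E)-2-nitrovinyl group on C13 | C=CC(=C)CCC1=C(C)CC[C@@H]([C@@H](C)CC/C=C(\C)CO[Si](C)(C)C(C)(C)C)[C@@H]1/C=C/[N+](=O)[O-]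
A4 | alternative 2 | nitro-substituted bicyclo[4.3.1]decene fused to ring A, with the C4=C5 bridgehead alkene | O=[N+]([O-])[C@@H]1CC=C2CCC3=C(C)CC[C@@H]([C@@H](C)CC/C=C(\C)CO[Si](C)(C)C(C)(C)C)[C@@H]3[C@@H]1C2
A5 | alternative 3 | methyl 2-diazo-3-(tert-butyldimethylsilyloxy)but-3-enoate carrying the ketal-protected ring A on C14 | COC(=O)C(=[N+]=[N-])C(O[Si](C)(C)C(C)(C)C)=C[C@@H]1CC2(OCCO2)CC[C@H]1[C@@H](C)CC/C=C(\C)CO[Si](C)(C)C(C)(C)C
A6 | alternative 3 | 2-[2-(triisopropylsilyloxy)ethyl]buta-1,3-diene | C=CC(=C)CCO[Si](C(C)C)(C(C)C)C(C)C
A7 | alternative 3 | ring C cycloheptadiene (C1 silyl enol ether, C2 ester, C4=C5) joined to ring A at C14 | COC(=O)C1=C(O[Si](C)(C)C(C)(C)C)[C@H]([C@@H]2CC3(OCCO3)CC[C@H]2[C@@H](C)CC/C=C(\C)CO[Si](C)(C)C(C)(C)C)CC(CCO[Si](C(C)C)(C(C)C)C(C)C)=CC1
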